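**Plan**

- Retrosynthesis: the aryl ether bond O–C1' is cut first (coumarin phenol plus a C10 epoxy alcohol), then both oxirane bonds C2'–O and C3'–O (back to an E enal), then C4'–C5' (vinylogous aldol of a senecioate dienolate with prenal). Chain atoms are numbered C1' (OCH2) to C7' and keep these numbers in every intermediate.
- Forward: the chain is joined at C4'–C5', C1' is brought to the aldehyde level, the oxirane (the only ring that is built; the coumarin rings are bought) is closed across C2'–C3', C1' is reduced and the coumarin is attached last by O-alkylation.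
- Enabling feature: the chain holds two trisubstituted alkenes, C2'=C3' and C6'=C7'. Once C1' is a formyl group, only C2'=C3' is conjugated and electrophilic, so a nucleophilic peroxide builds the oxirane ring there and leaves the isobutenyl alkene alone.
- Stereochemistry: C5' (R) comes from a catalytic enantioselective vinylogous Mukaiyama aldol. C3' (R) comes from the chiral phosphate counter-anion in the iminium epoxidation. C2' follows from the E geometry, which the ring closure carries into the C1'/C4' trans relation.

Key step: step 6

Assumption: the catalyst antipode named in step 2 is taken as the one that delivers the stated face (Re face of the prenal carbonyl), and the mirror-image catalyst would be used if the sense of induction proved to be the reverse. In step 6 the catalyst is used as the enantiomer that delivers the stated face (Re face of C3').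

**Step 1**
Reactants: 1 methyl 3-methylbut-2-enoate
Product: 3 tert-butyl[(1-methoxy-3-methylbuta-1,3-dien-1-yl)oxy]dimethylsilane, via lithium dienolate 2 (not isolated)
Conditions: LiN(iPr)2, THF, −78 °C; then TBSCl, DMPU, −78 °C to rt
Reagents that add atoms: tert-butyldimethylsilyl chloride, CC(C)(C)[Si](C)(C)Cl
Why: LiN(iPr)2 removes a γ-proton of the senecioate to give the extended lithium dienolate 2, which is silylated on oxygen in the presence of DMPU (silyl ketene acetal formation), and since no stereocentre arises and the next step runs through an open transition state the ketene acetal geometry does not matter.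

**Step 2**
Reactants: 3 tert-butyl[(1-methoxy-3-methylbuta-1,3-dien-1-yl)oxy]dimethylsilane; 4 3-methylbut-2-enal (prenal)
Product: 6 methyl (2E,5R)-5-hydroxy-3,7-dimethylocta-2,6-dienoate, via trichlorosilyl ether 5 (not isolated)
Conditions: SiCl4 (1.1 equiv), (R,R)-N,N'-bis(3,5-dimethyl-4-oxido-4,5-dihydro-3H-dinaphtho[2,1-d:1',2'-f][1,3,2]diazaphosphepin-4-yl)-N,N'-dimethylpentane-1,5-diamine (2 mol %), iPr2NEt (5 mol %), CH2Cl2, −78 °C; then aq NaHCO3
Reagents that add atoms: none
Why: Vinylogous Mukaiyama aldol under Lewis-base-activated SiCl4 catalysis: the bisphosphoramide-bound trichlorosilyl cation activates prenal, the dienolate attacks through its γ-carbon (the future C4') in an open transition state on the Re face of the carbonyl, which sets C5' as R, the E enoate forms from the s-trans dienolate, and trichlorosilyl ether 5 is hydrolysed on bicarbonate work-up.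

**Step 3**
Reactants: 6 methyl (2E,5R)-5-hydroxy-3,7-dimethylocta-2,6-dienoate
Product: 7 methyl (2E,5R)-5-(tert-butyldimethylsilyloxy)-3,7-dimethylocta-2,6-dienoate
Conditions: TBSCl, imidazole, DMF, rt
Reagents that add atoms: tert-butyldimethylsilyl chloride, CC(C)(C)[Si](C)(C)Cl
Why: Imidazole-mediated silyl ether formation on the secondary allylic hydroxyl exchanges only the O–H hydrogen, so C5' and the E enoate are untouched, and it masks the hydroxyl against lactonisation, oxidation and iminium chemistry in the following steps.

**Step 4**
Reactants: 7 methyl (2E,5R)-5-(tert-butyldimethylsilyloxy)-3,7-dimethylocta-2,6-dienoate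
Product: 8 (2E,5R)-5-(tert-butyldimethylsilyloxy)-3,7-dimethylocta-2,6-dien-1-ol
Conditions: iBu2AlH, CH2Cl2, −78 °C; then aq potassium sodium tartrate
Reagents that add atoms: none
Why: iBu2AlH reduces the conjugated ester by 1,2-hydride delivery to the allylic alcohol at −78 °C (ester reduction) without touching the silyl ether or either alkene, so geometry and configuration are carried over.

**Step 5**
Reactants: 8 (2E,5R)-5-(tert-butyldimethylsilyloxy)-3,7-dimethylocta-2,6-dien-1-ol
Product: 9 (2E,5R)-5-(tert-butyldimethylsilyloxy)-3,7-dimethylocta-2,6-dienal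
Conditions: activated MnO2, CH2Cl2, rt
Reagents that add atoms: none
Why: MnO2 oxidises only the allylic primary alcohol to the enal under neutral heterogeneous conditions (allylic oxidation), which keeps the E geometry, the silyl ether and the isolated alkene intact and stops at the aldehyde.

**Step 6**
Reactants: 9 (2E,5R)-5-(tert-butyldimethylsilyloxy)-3,7-dimethylocta-2,6-dienal
Product: 13 (2S,3R)-3-[(2R)-2-(tert-butyldimethylsilyloxy)-4-methylpent-3-en-1-yl]-3-methyloxirane-2-carbaldehyde, via iminium ion 10 (not isolated), via peroxy enamine 11 (not isolated), via epoxy iminium ion 12 (not isolated)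
Conditions: tBuOOH (1.1 equiv, in decane), bis[3,5-bis(trifluoromethyl)benzyl]ammonium 3,3'-bis(2,4,6-triisopropylphenyl)-1,1'-binaphthyl-2,2'-diyl phosphate (10 mol %; antipode chosen for the R configuration at C3'), tBuOMe, 0 °C
Reagents that add atoms: tert-butyl hydroperoxide, CC(C)(C)OO
Why: The secondary ammonium salt condenses with enal 9 to iminium ion 10, held as a tight ion pair with the chiral phosphate; tert-butyl hydroperoxide adds at C3' to give peroxy enamine 11, whose enamine carbon C2' attacks the proximal peroxide oxygen with loss of tert-butoxide to give epoxy iminium ion 12, and hydrolysis releases 13 and the amine. The closest known reaction type is the counter-anion-directed iminium epoxidation of β,β-disubstituted enals with alkyl hydroperoxides, a Weitz–Scheffer-type nucleophilic epoxidation. The oxirane closes by a 3-exo-tet displacement at oxygen. The quaternary centre C3' (R) is set in the conjugate addition by the phosphate anion, which shields one face of the ion pair so that the peroxide enters on the Re face of C3'; C2' (S in the aldehyde) follows because the new C3'–O bond already lies parallel to the enamine p orbital, so closure on that same face without rotation about C2'–C3' turns the E geometry into the C1'/C4' trans relation. The step needs chemoselectivity for C2'=C3' over the equally substituted C6'=C7' alkene, and polarity secures it: only the alkene conjugated to the iminium carbon C1' is electrophilic, whereas the isobutenyl alkene is inert to a nucleophilic peroxide. The remote C5' centre is not expected to override the catalyst, and the poor silanolate leaving group together with the low temperature should hold back dienamine-mediated E/Z scrambling and vinylogous elimination.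

**Step 7**
Reactants: 13 (2S,3R)-3-[(2R)-2-(tert-butyldimethylsilyloxy)-4-methylpent-3-en-1-yl]-3-methyloxirane-2-carbaldehyde
Product: 14 [(2R,3R)-3-[(2R)-2-(tert-butyldimethylsilyloxy)-4-methylpent-3-en-1-yl]-3-methyloxiran-2-yl]methanol
Conditions: NaBH4, MeOH, 0 °C
Reagents that add atoms: none
Why: Carbonyl reduction by NaBH4 at 0 °C is much faster than oxirane opening or Payne rearrangement, no stereocentre is touched, and the descriptor of C2' changes from S to R only because C1' now ranks below C3' in the CIP order.

**Step 8**
Reactants: 14 [(2R,3R)-3-[(2R)-2-(tert-butyldimethylsilyloxy)-4-methylpent-3-en-1-yl]-3-methyloxiran-2-yl]methanol; 15 7-hydroxy-8-methoxy-2H-chromen-2-one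
Product: 16 7-{[(2R,3R)-3-[(2R)-2-(tert-butyldimethylsilyloxy)-4-methylpent-3-en-1-yl]-3-methyloxiran-2-yl]methoxy}-8-methoxy-2H-chromen-2-one
Conditions: PPh3, iPrO2CN=NCO2iPr, THF, 0 °C to rt
Reagents that add atoms: none
Why: Mitsunobu etherification: the acidic coumarin phenol displaces the activated primary C1' hydroxyl in an SN2 reaction under neutral conditions, so no stereocentre is involved and the oxirane, the silyl ether and the lactone are left alone.

**Step 9**
Reactants: 16 7-{[(2R,3R)-3-[(2R)-2-(tert-butyldimethylsilyloxy)-4-methylpent-3-en-1-yl]-3-methyloxiran-2-yl]methoxy}-8-methoxy-2H-chromen-2-one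
Product: 17 7-{[(2R,3R)-3-[(2R)-2-hydroxy-4-methylpent-3-en-1-yl]-3-methyloxiran-2-yl]methoxy}-8-methoxy-2H-chromen-2-one
Conditions: Bu4NF, AcOH, THF, 0 °C to rt
Reagents that add atoms: none
Why: Fluoride-driven cleavage of the Si–O bond (desilylation) frees the C5' hydroxyl with retention, and the acetic acid buffer keeps the medium from opening the coumarin lactone or the oxirane.

**Compound list**

1 | methyl 3-methylbut-2-enoate | CC(C)=CC(=O)OC | starting material
2 | lithium 1-methoxy-3-methylbuta-1,3-dien-1-olate | COC(O[Li])=CC(C)=C | intermediate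
3 | tert-butyl[(1-methoxy-3-methylbuta-1,3-dien-1-yl)oxy]dimethylsilane (ketene acetal geometry not defined, used as formed) | COC(O[Si](C)(C)C(C)(C)C)=CC(C)=C | intermediate
4 | 3-methylbut-2-enal (prenal) | CC(C)=CC=O | starting material
5 | methyl (2E,5R)-3,7-dimethyl-5-(trichlorosilyloxy)octa-2,6-dienoate | COC(=O)/C=C(\C)C[C@@H](O[Si](Cl)(Cl)Cl)C=C(C)C | intermediate
6 | methyl (2E,5R)-5-hydroxy-3,7-dimethylocta-2,6-dienoate | COC(=O)/C=C(\C)C[C@@H](O)C=C(C)C | intermediate
7 | methyl (2E,5R)-5-(tert-butyldimethylsilyloxy)-3,7-dimethylocta-2,6-dienoate | COC(=O)/C=C(\C)C[C@@H](O[Si](C)(C)C(C)(C)C)C=C(C)C | intermediate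
8 | (2E,5R)-5-(tert-butyldimethylsilyloxy)-3,7-dimethylocta-2,6-dien-1-ol | OC/C=C(\C)C[C@@H](O[Si](C)(C)C(C)(C)C)C=C(C)C | intermediate
9 | (2E,5R)-5-(tert-butyldimethylsilyloxy)-3,7-dimethylocta-2,6-dienal | O=C/C=C(\C)C[C@@H](O[Si](C)(C)C(C)(C)C)C=C(C)C | intermediate
10 | (2E,5R)-N,N-bis[3,5-bis(trifluoromethyl)benzyl]-5-(tert-butyldimethylsilyloxy)-3,7-dimethylocta-2,6-dien-1-iminium (cation of the ion pair with the chiral phosphate) | FC(F)(F)c1cc(C[N+](Cc2cc(cc(c2)C(F)(F)F)C(F)(F)F)=C/C=C(\C)C[C@@H](O[Si](C)(C)C(C)(C)C)C=C(C)C)cc(c1)C(F)(F)F | intermediate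
11 | (1E,3R,5R)-N,N-bis[3,5-bis(trifluoromethyl)benzyl]-3-(tert-butylperoxy)-5-(tert-butyldimethylsilyloxy)-3,7-dimethylocta-1,6-dien-1-amine | FC(F)(F)c1cc(CN(Cc2cc(cc(c2)C(F)(F)F)C(F)(F)F)/C=C/[C@](C)(OOC(C)(C)C)C[C@@H](O[Si](C)(C)C(C)(C)C)C=C(C)C)cc(c1)C(F)(F)F | intermediate
12 | N,N-bis[3,5-bis(trifluoromethyl)benzyl]-1-{(2R,3R)-3-[(2R)-2-(tert-butyldimethylsilyloxy)-4-methylpent-3-en-1-yl]-3-methyloxiran-2-yl}methaniminium (cation of the ion pair with the chiral phosphate) | FC(F)(F)c1cc(C[N+](Cc2cc(cc(c2)C(F)(F)F)C(F)(F)F)=C[C@H]2O[C@]2(C)C[C@@H](O[Si](C)(C)C(C)(C)C)C=C(C)C)cc(c1)C(F)(F)F | intermediate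
13 | (2S,3R)-3-[(2R)-2-(tert-butyldimethylsilyloxy)-4-methylpent-3-en-1-yl]-3-methyloxirane-2-carbaldehyde | O=C[C@H]1O[C@]1(C)C[C@@H](O[Si](C)(C)C(C)(C)C)C=C(C)C | intermediate
14 | [(2R,3R)-3-[(2R)-2-(tert-butyldimethylsilyloxy)-4-methylpent-3-en-1-yl]-3-methyloxiran-2-yl]methanol | OC[C@H]1O[C@]1(C)C[C@@H](O[Si](C)(C)C(C)(C)C)C=C(C)C | intermediate
15 | 7-hydroxy-8-methoxy-2H-chromen-2-one (daphnetin 8-methyl ether) | COc1c(O)ccc2ccc(=O)oc12 | starting material
16 | 7-{[(2R,3R)-3-[(2R)-2-(tert-butyldimethylsilyloxy)-4-methylpent-3-en-1-yl]-3-methyloxiran-2-yl]methoxy}-8-methoxy-2H-chromen-2-one | COc1c(OC[C@H]2O[C@]2(C)C[C@@H](O[Si](C)(C)C(C)(C)C)C=C(C)C)ccc2ccc(=O)oc12 | intermediate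
17 | 7-{[(2R,3R)-3-[(2R)-2-hydroxy-4-methylpent-3-en-1-yl]-3-methyloxiran-2-yl]methoxy}-8-methoxy-2H-chromen-2-one | COc1c(OC[C@H]2O[C@]2(C)C[C@@H](O)C=C(C)C)ccc2ccc(=O)oc12 | target

**Step count**

Total step count: 9. Longest linear sequence: 9 steps (1 to 17).

**Steps most likely to fail**

Step 6. The iminium ion can equilibrate with its dienamine (γ-deprotonation at C4' or at the C3' methyl) and so scramble the E geometry before the peroxide adds. The resident C5' centre may also work against the catalyst, and the epoxy aldehyde may degrade on isolation; the result would be poor diastereocontrol in the oxirane. The fallback sets out from allylic alcohol 8 and uses a Sharpless asymmetric epoxidation (Ti(OiPr)4, D-(−)-diethyl tartrate, tBuOOH, 4 Å molecular sieves, CH2Cl2, −20 °C). The titanium-bound allylic alkoxide directs the peroxide to C2'=C3' only, and the syn oxygen delivery turns the E geometry into the trans relation. The tartrate sets both oxirane centres; the D-(−) antipode is chosen because it is opposite to the L-(+)-tartrate that converts geraniol into its (2S,3S) epoxide. This should give epoxy alcohol 14 directly, so steps 5, 6 and 7 drop out and the route is rejoined at 14; no compound outside the list is made (F0).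

Step 2. Enantiofacial control may erode with the small β,β-disubstituted enal, some Z enoate may form and lactonise, and the allylic trichlorosilyl ether may ionise. The fallback sets out from prenal 4. Enantioselective propargylation with allenylboronic acid pinacol ester, catalysed by 3,3'-bis(2,4,6-triisopropylphenyl)-1,1'-binaphthyl-2,2'-diyl hydrogen phosphate (antipode chosen for the R alcohol; toluene, 4 Å molecular sieves, low temperature), should give (4R)-6-methylhept-5-en-1-yn-4-ol F1. Silylation (TBSCl, imidazole, DMF) would give tert-butyldimethyl{[(4R)-6-methylhept-5-en-1-yn-4-yl]oxy}silane F2. Zirconium-catalysed methylalumination of the terminal alkyne (AlMe3, Cp2ZrCl2, CH2Cl2, 0 °C) adds methyl and aluminium syn to give [(1E,4R)-4-(tert-butyldimethylsilyloxy)-2,6-dimethylhepta-1,5-dien-1-yl]dimethylalane F3, which is trapped in the same flask with paraformaldehyde. This should give allylic alcohol 8 with the E geometry fixed by the syn addition; steps 1 to 4 are replaced and the route is rejoined at 8.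

Step 9. Basic fluoride may attack the coumarin lactone, and if the hindered secondary silyl ether cleaves slowly, prolonged exposure may let the liberated C5' alkoxide open the oxirane. The fallback sets out from epoxy alcohol 14 and removes the silyl group before the coumarin is present (Bu4NF, AcOH, THF, 0 °C), to give [(2R,3R)-3-[(2R)-2-hydroxy-4-methylpent-3-en-1-yl]-3-methyloxiran-2-yl]methanol F4. The Mitsunobu etherification with phenol 15 is then run with one equivalent each of PPh3 and iPrO2CN=NCO2iPr at 0 °C, relying on faster activation of the primary C1' hydroxyl over the secondary allylic C5' hydroxyl. This should give target 17 directly, so the route is rejoined at 17 with the same number of steps.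

**Further compounds**

F0 | step 6 | none | none
F1 | step 2 | (4R)-6-methylhept-5-en-1-yn-4-ol | C#CC[C@@H](O)C=C(C)C
F2 | step 2 | tert-butyldimethyl{[(4R)-6-methylhept-5-en-1-yn-4-yl]oxy}silane | C#CC[C@@H](O[Si](C)(C)C(C)(C)C)C=C(C)C
F3 | step 2 | [(1E,4R)-4-(tert-butyldimethylsilyloxy)-2,6-dimethylhepta-1,5-dien-1-yl]dimethylalane | C[Al](C)/C=C(\C)C[C@@H](O[Si](C)(C)C(C)(C)C)C=C(C)C
F4 | step 9 | [(2R,3R)-3-[(2R)-2-hydroxy-4-methylpent-3-en-1-yl]-3-methyloxiran-2-yl]methanol | OC[C@H]1O[C@]1(C)C[C@@H](O)C=C(C)C
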